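The retrosynthesis cuts, in order: the six O–benzyl bonds; the ester C–O bond between the C4 propenoic acid and the lactate oxygen; the Cα=Cβ bond of that acid (back to C4–CHO and malonic acid); then C3a–C7a, C6–C7 and C7–O of the benzofuran together; finally O1–C(alkyne), C2–C3 (aldol) and furan C2'–CH2.
The enabling feature is that ring B (C3a, C4–C7, C7a) carries the C7 hydroxyl next to C7a–O1, while C3a is tied to O1 through C3–C2 (ring C). An ynol ether (C7a, C7) and a tethered furan (C3a, C4, C5, C6 and the oxygen that ends on C7) leave exactly this O1–C7a–C7–OH edge after cycloisomerisation.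
In the forward direction, 3-furaldehyde is masked, homologated at C2' to a furylacetyl imide and joined to ring A by an aldol reaction. The carbinol becomes a terminal ynol ether, and one gold-catalysed step closes ring C and builds ring B. The C3 carbon is then oxidised to the methyl ester, the C4 acetal is extended to the (E)-propenoic acid, the ring D lactate is attached, and all benzyl groups are removed.
C2 and C3 come from an Evans syn aldol with (S)-4-benzyloxazolidin-2-one (syn aldol = 2,3-trans ring C). The lactate centre is bought with (R)-danshensu, and the E alkene comes from the decarboxylative Knoevenagel–Doebner condensation.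

Key step: step 10

Remark: positions are numbered as in 2,3-dihydro-1-benzofuran, furan positions carry primes, ring A is the C2 aryl group and ring D the aryl group of the lactate. (R)-Danshensu is assumed to be purchasable as the enantiopure free acid.

Step 1
Reactants: 1 3-furaldehyde
Product: 2 2-(furan-3-yl)-1,3-dioxolane
Conditions: HOCH2CH2OH, p-TsOH·H2O (cat.), toluene, reflux, Dean–Stark
Reagents that add atoms: ethylene glycol, OCCO
Why: Acid-catalysed acetalisation with azeotropic water removal masks the future C4 formyl carbon as a base-stable dioxolane that also directs the next metalation.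

Step 2
Reactants: 2 2-(furan-3-yl)-1,3-dioxolane
Product: 4 2-(2-iodofuran-3-yl)-1,3-dioxolane, via lithiofuran 3 (not isolated)
Conditions: n-BuLi, THF, −78 → −20 °C; I2, THF, −78 °C
Reagents that add atoms: iodine, [I][I]; n-butyllithium, [Li]CCCC (lithium in 3 only)
Why: In this directed ortho-metalation the acetal oxygens and the intrinsic acidity of the furan α-position both favour C2' over C5', and iodinolysis of 3 fixes the halogen there.

Step 3
Reactants: 4 2-(2-iodofuran-3-yl)-1,3-dioxolane; 5 ethyl bromoacetate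
Product: 7 ethyl 2-[3-(1,3-dioxolan-2-yl)furan-2-yl]acetate, via Reformatsky reagent 6 (not isolated)
Conditions: 5, Zn, Me3SiCl (cat.), THF, 40 °C; then 4, Pd2(dba)3 (cat.), 2-dicyclohexylphosphino-2',4',6'-triisopropylbiphenyl (cat.), THF, 50 °C
Reagents that add atoms: zinc, [Zn] (in 6 only)
Why: In the Reformatsky–Negishi cross-coupling zerovalent palladium inserts into the C–I bond and the zinc enolate 6 transfers the CH2CO2Et unit without strong base, a process well established for heteroaryl halides.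

Step 4
Reactants: 7 ethyl 2-[3-(1,3-dioxolan-2-yl)furan-2-yl]acetate
Product: 8 2-[3-(1,3-dioxolan-2-yl)furan-2-yl]acetic acid
Conditions: LiOH, THF/H2O, 0 °C → rt; then cold 0.5 M HCl to pH 4, immediate extraction
Reagents that add atoms: lithium hydroxide, [Li+].[OH-]
Why: Ester saponification leaves the acetal untouched as long as the acidification is brief, cold and stopped at pH 4.

Step 5
Reactants: 8 2-[3-(1,3-dioxolan-2-yl)furan-2-yl]acetic acid; 9 (S)-4-benzyl-1,3-oxazolidin-2-one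
Product: 11 (S)-4-benzyl-3-{2-[3-(1,3-dioxolan-2-yl)furan-2-yl]acetyl}-1,3-oxazolidin-2-one, via mixed pivalic anhydride 10 (not isolated)
Conditions: t-BuCOCl, Et3N, THF, −20 °C; then LiCl, 9, −20 °C → rt
Reagents that add atoms: pivaloyl chloride, CC(C)(C)C(=O)Cl (in 10 only)
Why: In this mixed-anhydride N-acylation the LiCl/Et3N-activated oxazolidinone attacks the less hindered furylacetyl carbonyl of 10.

Step 6
Reactants: 11 (S)-4-benzyl-3-{2-[3-(1,3-dioxolan-2-yl)furan-2-yl]acetyl}-1,3-oxazolidin-2-one; 12 3,4-bis(benzyloxy)benzaldehyde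
Product: 15 (S)-4-benzyl-3-{(2R,3S)-3-[3,4-bis(benzyloxy)phenyl]-2-[3-(1,3-dioxolan-2-yl)furan-2-yl]-3-hydroxypropanoyl}-1,3-oxazolidin-2-one, via (Z)-boron enolate 13 (not isolated), via boron aldolate 14 (not isolated)
Conditions: n-Bu2BOTf, Et3N, CH2Cl2, −78 → 0 °C; 12, −78 → 0 °C; then pH 7 buffer, MeOH, 30% H2O2, 0 °C
Reagents that add atoms: dibutylboron triflate, CCCCB(CCCC)OS(=O)(=O)C(F)(F)F (in 13 and 14 only)
Why: In the Evans syn aldol, soft enolisation gives the (Z)-boron enolate 13, which reacts through a chair Zimmerman–Traxler transition state on the face remote from the benzyl group of the (S)-auxiliary, setting both centres as the (2R,3S) syn pair that becomes 2,3-trans in ring C.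

Step 7
Reactants: 15 the syn aldol imide
Product: 16 (1S,2R)-1-[3,4-bis(benzyloxy)phenyl]-2-[3-(1,3-dioxolan-2-yl)furan-2-yl]propane-1,3-diol
Conditions: LiBH4, MeOH (1 equiv), THF, 0 °C
Reagents that add atoms: none
Why: Reductive cleavage of the imide with LiBH4 releases the auxiliary, touches neither stereocentre, and takes the carboxyl carbon to the alcohol level, where retro-aldol cleavage and enolisation cannot occur in the strongly basic steps that follow.

Step 8
Reactants: 16 the 1,3-diol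
Product: 17 (1S,2R)-1-[3,4-bis(benzyloxy)phenyl]-2-[3-(1,3-dioxolan-2-yl)furan-2-yl]-3-[(triisopropylsilyl)oxy]propan-1-ol
Conditions: i-Pr3SiCl, imidazole, CH2Cl2/DMF, 0 °C
Reagents that add atoms: chlorotriisopropylsilane, CC(C)[Si](Cl)(C(C)C)C(C)C
Why: This sterically controlled silylation takes the primary hydroxyl only, and triisopropylsilyl is preferred to smaller silyl groups because it resists migration to the neighbouring potassium alkoxide of the next step.

Step 9
Reactants: 17 the mono-silylated diol; 18 trichloroethylene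
Product: 22 {[(2R,3S)-3-[3,4-bis(benzyloxy)phenyl]-2-[3-(1,3-dioxolan-2-yl)furan-2-yl]-3-(ethynyloxy)propyl]oxy}triisopropylsilane, via (E)-1,2-dichlorovinyl ether 19 (not isolated), via chloroethynyl ether 20 (not isolated), via lithium acetylide 21 (not isolated)
Conditions: KH, THF, 0 °C; 18, −50 °C → rt; then n-BuLi, −78 → −40 °C; H2O, −78 → 0 °C; work-up and concentration below 10 °C, used at once
Reagents that add atoms: n-butyllithium, [Li]CCCC (lithium in 21 only)
Why: In this one-pot ynol ether synthesis the potassium alkoxide adds anti to dichloroacetylene formed in situ to give 19, n-BuLi then causes β-elimination to 20 and chlorine–lithium exchange to 21, and water protonates 21, with configuration retained because the C–O bond at the stereocentre is never broken.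

Step 10
Reactants: 22 the furan-tethered terminal ynol ether
Product: 25 (2S,3R)-2-[3,4-bis(benzyloxy)phenyl]-4-(1,3-dioxolan-2-yl)-3-{[(triisopropylsilyl)oxy]methyl}-2,3-dihydro-1-benzofuran-7-ol, via oxepine 23 (not isolated), via arene oxide 24 (not isolated)
Conditions: Ph3PAuNTf2 (3 mol %), 4 Å molecular sieves, CH2Cl2, −20 °C → rt
Reagents that add atoms: none
Why: Monovalent gold coordinates the ynol ether and polarises it towards a gold-bound ketene oxonium ion, whose oxygen-bearing carbon (future C7a) is attacked by the tethered furan carbon C2' (future C3a) in a 5-exo-dig closure that forms ring C and a cyclopropyl gold carbenoid. Cleavage of the C2'–O bond opens the furan to a (Z)-dienal gold carbene, the freed carbonyl oxygen adds to the carbene carbon (future C7), gold is released, and oxepine 23 closes by a disrotatory 6π electrocyclisation (C6–C7 bond, six-membered ring B) to arene oxide 24. Heterolysis of the C6–O bond of 24 gives a cyclohexadienyl cation with charge at C7a, where O1 stabilises it, whereas heterolysis of C7–O gives a cation that O1 cannot reach, so loss of H7 leaves the hydroxyl on C7 and not on C6. The closest known reaction type is the gold-catalysed furan–yne phenol synthesis with ynol ether and ynamide tethers, which delivers 7-hydroxy-2,3-dihydrobenzofurans and 7-hydroxyindolines at or below room temperature. No stereocentre is created in 25 (those of 24 vanish on aromatisation), and C2 and C3 pass through unchanged because the medium is neutral and C3 still bears a silyloxymethyl group instead of an enolisable ester. The furan must win over ring A, the acetal oxygens and adventitious water as the nucleophile, which the higher π-nucleophilicity of a 2-alkylfuran, the short three-atom tether, the low temperature and the molecular sieves should secure.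

Step 11
Reactants: 25 the C7 phenol
Product: 26 {[(2S,3R)-7-(benzyloxy)-2-[3,4-bis(benzyloxy)phenyl]-4-(1,3-dioxolan-2-yl)-2,3-dihydro-1-benzofuran-3-yl]methoxy}triisopropylsilane
Conditions: BnBr, K2CO3, DMF, rt
Reagents that add atoms: benzyl bromide, BrCc1ccccc1
Why: Williamson etherification caps the oxidation-sensitive phenol with the same group that protects the other phenols, so one final operation removes them all.

Step 12
Reactants: 26 the silyl ether
Product: 27 [(2S,3R)-7-(benzyloxy)-2-[3,4-bis(benzyloxy)phenyl]-4-(1,3-dioxolan-2-yl)-2,3-dihydro-1-benzofuran-3-yl]methanol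
Conditions: n-Bu4NF, THF, rt
Reagents that add atoms: none
Why: Fluoride-induced desilylation is orthogonal to the acetal and the benzyl ethers, and at this stage no base-sensitive centre is present.

Step 13
Reactants: 27 the primary alcohol
Product: 29 (2S,3S)-7-(benzyloxy)-2-[3,4-bis(benzyloxy)phenyl]-4-(1,3-dioxolan-2-yl)-2,3-dihydro-1-benzofuran-3-carboxylic acid, via aldehyde 28 (not isolated)
Conditions: 2,2,6,6-tetramethylpiperidin-1-oxyl (cat.), NaClO2, NaOCl (cat.), MeCN/phosphate buffer pH 6.7, 35 °C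
Reagents that add atoms: sodium chlorite, [Na+].[O-]Cl=O
Why: In this nitroxyl-catalysed oxidation with chlorite as terminal oxidant the buffered medium spares the acetal, hypochlorite stays at catalytic level so the electron-rich rings should not be chlorinated, and the epimerisable aldehyde 28 is consumed as fast as it forms.

Step 14
Reactants: 29 the C3 carboxylic acid
Product: 30 methyl (2S,3S)-7-(benzyloxy)-2-[3,4-bis(benzyloxy)phenyl]-4-(1,3-dioxolan-2-yl)-2,3-dihydro-1-benzofuran-3-carboxylate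
Conditions: MeI, KHCO3, DMF, rt
Reagents that add atoms: iodomethane, IC
Why: SN2 O-alkylation of the carboxylate needs only hydrogencarbonate, a base too weak to deprotonate C3 or to trigger β-elimination of O1.

Step 15
Reactants: 30 the acetal methyl ester
Product: 31 methyl (2S,3S)-7-(benzyloxy)-2-[3,4-bis(benzyloxy)phenyl]-4-formyl-2,3-dihydro-1-benzofuran-3-carboxylate
Conditions: 1 M HCl, THF, rt
Reagents that add atoms: water, O
Why: Acid-catalysed hydrolysis of an aryl dioxolane is fast under conditions that leave the methyl ester, the benzyl ethers and the ring C ether intact.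

Step 16
Reactants: 31 the C4 aldehyde; 32 malonic acid
Product: 34 (2E)-3-{(2S,3S)-7-(benzyloxy)-2-[3,4-bis(benzyloxy)phenyl]-3-(methoxycarbonyl)-2,3-dihydro-1-benzofuran-4-yl}prop-2-enoic acid, via arylidenemalonic acid 33 (not isolated)
Conditions: 32, pyridine, piperidine (cat.), 80 °C
Reagents that add atoms: none
Why: Knoevenagel–Doebner condensation followed by decarboxylation of 33 gives the thermodynamically favoured E acid, and any reversible deprotonation at C3 returns the more stable 2,3-trans isomer dictated by the fixed C2 centre.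

Step 17
Reactants: 35 (R)-3-(3,4-dihydroxyphenyl)lactic acid (danshensu)
Product: 36 benzyl (2R)-3-[3,4-bis(benzyloxy)phenyl]-2-hydroxypropanoate
Conditions: BnBr, K2CO3, DMF, rt
Reagents that add atoms: benzyl bromide, BrCc1ccccc1
Why: In this Williamson and carboxylate alkylation K2CO3 ionises only the acid and the two phenols, so the secondary alcohol stays free and its stereocentre is not involved.

Step 18
Reactants: 34 the propenoic acid; 36 the tribenzyl lactate
Product: 38 benzyl (2R)-3-[3,4-bis(benzyloxy)phenyl]-2-{[(2E)-3-{(2S,3S)-7-(benzyloxy)-2-[3,4-bis(benzyloxy)phenyl]-3-(methoxycarbonyl)-2,3-dihydro-1-benzofuran-4-yl}prop-2-enoyl]oxy}propanoate, via O-acylisourea 37 (not isolated)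
Conditions: DCC, 4-(dimethylamino)pyridine (cat.), CH2Cl2, 0 °C → rt
Reagents that add atoms: N,N'-dicyclohexylcarbodiimide, C1CCCCC1N=C=NC1CCCCC1 (in 37 only)
Why: Steglich esterification acylates the alcohol oxygen of 36 without breaking its C–O bond, so the R configuration is retained, and cinnamic-type acids are good partners for it.

Step 19
Reactants: 38 the hexabenzyl precursor
Product: 39 monomethyl lithospermate
Conditions: BCl3, C6HMe5, CH2Cl2, −78 → 0 °C; then MeOH/H2O
Reagents that add atoms: none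
Why: In this Lewis-acid debenzylation BCl3 ionises the five aryl benzyl ethers and, on warming, the benzyl ester, and pentamethylbenzene traps each benzyl cation by Friedel–Crafts alkylation, while the alkene (which hydrogenolysis would saturate), the methyl ester, the secondary cinnamate and the C2–O1 bond flanked by the ester should remain.

Compound list
1 | 3-furaldehyde | O=Cc1ccoc1 | starting material
2 | 2-(furan-3-yl)-1,3-dioxolane | c1occc1C1OCCO1 | intermediate
3 | [3-(1,3-dioxolan-2-yl)furan-2-yl]lithium | [Li]c1occc1C1OCCO1 | intermediate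
4 | 2-(2-iodofuran-3-yl)-1,3-dioxolane | Ic1occc1C1OCCO1 | intermediate
5 | ethyl bromoacetate | CCOC(=O)CBr | starting material
6 | bromo(2-ethoxy-2-oxoethyl)zinc | CCOC(=O)C[Zn]Br | intermediate
7 | ethyl 2-[3-(1,3-dioxolan-2-yl)furan-2-yl]acetate | CCOC(=O)Cc1occc1C1OCCO1 | intermediate
8 | 2-[3-(1,3-dioxolan-2-yl)furan-2-yl]acetic acid | OC(=O)Cc1occc1C1OCCO1 | intermediate
9 | (S)-4-benzyl-1,3-oxazolidin-2-one | O=C1N[C@@H](Cc2ccccc2)CO1 | starting material
10 | 2-[3-(1,3-dioxolan-2-yl)furan-2-yl]acetic pivalic anhydride | CC(C)(C)C(=O)OC(=O)Cc1occc1C1OCCO1 | intermediate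
11 | (S)-4-benzyl-3-{2-[3-(1,3-dioxolan-2-yl)furan-2-yl]acetyl}-1,3-oxazolidin-2-one | O=C(Cc1occc1C1OCCO1)N1[C@@H](Cc2ccccc2)COC1=O | intermediate
12 | 3,4-bis(benzyloxy)benzaldehyde | O=Cc1ccc(OCc2ccccc2)c(OCc2ccccc2)c1 | starting material
13 | (S)-4-benzyl-3-{(Z)-1-[(dibutylboranyl)oxy]-2-[3-(1,3-dioxolan-2-yl)furan-2-yl]ethenyl}-1,3-oxazolidin-2-one | CCCCB(CCCC)O/C(=C\c1occc1C1OCCO1)N1[C@@H](Cc2ccccc2)COC1=O | intermediate
14 | O-dibutylboranyl derivative of 15 (boron aldolate) | O=C([C@@H](c1occc1C1OCCO1)[C@H](OB(CCCC)CCCC)c1ccc(OCc2ccccc2)c(OCc2ccccc2)c1)N1[C@@H](Cc2ccccc2)COC1=O | intermediate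
15 | (S)-4-benzyl-3-{(2R,3S)-3-[3,4-bis(benzyloxy)phenyl]-2-[3-(1,3-dioxolan-2-yl)furan-2-yl]-3-hydroxypropanoyl}-1,3-oxazolidin-2-one | O=C([C@@H](c1occc1C1OCCO1)[C@H](O)c1ccc(OCc2ccccc2)c(OCc2ccccc2)c1)N1[C@@H](Cc2ccccc2)COC1=O | intermediate
16 | (1S,2R)-1-[3,4-bis(benzyloxy)phenyl]-2-[3-(1,3-dioxolan-2-yl)furan-2-yl]propane-1,3-diol | OC[C@@H](c1occc1C1OCCO1)[C@H](O)c1ccc(OCc2ccccc2)c(OCc2ccccc2)c1 | intermediate
17 | (1S,2R)-1-[3,4-bis(benzyloxy)phenyl]-2-[3-(1,3-dioxolan-2-yl)furan-2-yl]-3-[(triisopropylsilyl)oxy]propan-1-ol | CC(C)[Si](C(C)C)(C(C)C)OC[C@@H](c1occc1C1OCCO1)[C@H](O)c1ccc(OCc2ccccc2)c(OCc2ccccc2)c1 | intermediate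
18 | trichloroethylene | ClC=C(Cl)Cl | starting material
19 | {[(2R,3S)-3-[3,4-bis(benzyloxy)phenyl]-3-{[(E)-1,2-dichloroethenyl]oxy}-2-[3-(1,3-dioxolan-2-yl)furan-2-yl]propyl]oxy}triisopropylsilane | CC(C)[Si](C(C)C)(C(C)C)OC[C@@H](c1occc1C1OCCO1)[C@H](O/C(Cl)=C\Cl)c1ccc(OCc2ccccc2)c(OCc2ccccc2)c1 | intermediate
20 | {[(2R,3S)-3-[3,4-bis(benzyloxy)phenyl]-3-[(chloroethynyl)oxy]-2-[3-(1,3-dioxolan-2-yl)furan-2-yl]propyl]oxy}triisopropylsilane | CC(C)[Si](C(C)C)(C(C)C)OC[C@@H](c1occc1C1OCCO1)[C@H](OC#CCl)c1ccc(OCc2ccccc2)c(OCc2ccccc2)c1 | intermediate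
21 | lithium acetylide of 22 (lithium on the terminal alkyne carbon) | CC(C)[Si](C(C)C)(C(C)C)OC[C@@H](c1occc1C1OCCO1)[C@H](OC#C[Li])c1ccc(OCc2ccccc2)c(OCc2ccccc2)c1 | intermediate
22 | {[(2R,3S)-3-[3,4-bis(benzyloxy)phenyl]-2-[3-(1,3-dioxolan-2-yl)furan-2-yl]-3-(ethynyloxy)propyl]oxy}triisopropylsilane | CC(C)[Si](C(C)C)(C(C)C)OC[C@@H](c1occc1C1OCCO1)[C@H](OC#C)c1ccc(OCc2ccccc2)c(OCc2ccccc2)c1 | intermediate
23 | oxepine tautomer: 2,3-dihydrofuro[2,3-c]oxepine carrying the ring C substituents of 25, the dioxolanyl group on the carbon next to C3a, and the ring oxygen between future C6 and C7 | CC(C)[Si](C(C)C)(C(C)C)OC[C@H]1C2=C(C3OCCO3)C=COC=C2O[C@@H]1c1ccc(OCc2ccccc2)c(OCc2ccccc2)c1 | intermediate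
24 | C6–C7 arene oxide (6,7-epoxy-6,7-dihydrobenzofuran valence tautomer of 23, epoxide face undefined) | CC(C)[Si](C(C)C)(C(C)C)OC[C@H]1C2=C(O[C@@H]1c1ccc(OCc3ccccc3)c(OCc3ccccc3)c1)C1OC1C=C2C1OCCO1 | intermediate
25 | (2S,3R)-2-[3,4-bis(benzyloxy)phenyl]-4-(1,3-dioxolan-2-yl)-3-{[(triisopropylsilyl)oxy]methyl}-2,3-dihydro-1-benzofuran-7-ol | CC(C)[Si](C(C)C)(C(C)C)OC[C@H]1c2c(C3OCCO3)ccc(O)c2O[C@@H]1c1ccc(OCc2ccccc2)c(OCc2ccccc2)c1 | intermediate
26 | {[(2S,3R)-7-(benzyloxy)-2-[3,4-bis(benzyloxy)phenyl]-4-(1,3-dioxolan-2-yl)-2,3-dihydro-1-benzofuran-3-yl]methoxy}triisopropylsilane | CC(C)[Si](C(C)C)(C(C)C)OC[C@H]1c2c(C3OCCO3)ccc(OCc3ccccc3)c2O[C@@H]1c1ccc(OCc2ccccc2)c(OCc2ccccc2)c1 | intermediate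
27 | [(2S,3R)-7-(benzyloxy)-2-[3,4-bis(benzyloxy)phenyl]-4-(1,3-dioxolan-2-yl)-2,3-dihydro-1-benzofuran-3-yl]methanol | OC[C@H]1c2c(C3OCCO3)ccc(OCc3ccccc3)c2O[C@@H]1c1ccc(OCc2ccccc2)c(OCc2ccccc2)c1 | intermediate
28 | (2S,3S)-7-(benzyloxy)-2-[3,4-bis(benzyloxy)phenyl]-4-(1,3-dioxolan-2-yl)-2,3-dihydro-1-benzofuran-3-carbaldehyde | O=C[C@H]1c2c(C3OCCO3)ccc(OCc3ccccc3)c2O[C@@H]1c1ccc(OCc2ccccc2)c(OCc2ccccc2)c1 | intermediate
29 | (2S,3S)-7-(benzyloxy)-2-[3,4-bis(benzyloxy)phenyl]-4-(1,3-dioxolan-2-yl)-2,3-dihydro-1-benzofuran-3-carboxylic acid | OC(=O)[C@H]1c2c(C3OCCO3)ccc(OCc3ccccc3)c2O[C@@H]1c1ccc(OCc2ccccc2)c(OCc2ccccc2)c1 | intermediate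
30 | methyl (2S,3S)-7-(benzyloxy)-2-[3,4-bis(benzyloxy)phenyl]-4-(1,3-dioxolan-2-yl)-2,3-dihydro-1-benzofuran-3-carboxylate | COC(=O)[C@H]1c2c(C3OCCO3)ccc(OCc3ccccc3)c2O[C@@H]1c1ccc(OCc2ccccc2)c(OCc2ccccc2)c1 | intermediate
31 | methyl (2S,3S)-7-(benzyloxy)-2-[3,4-bis(benzyloxy)phenyl]-4-formyl-2,3-dihydro-1-benzofuran-3-carboxylate | COC(=O)[C@H]1c2c(C=O)ccc(OCc3ccccc3)c2O[C@@H]1c1ccc(OCc2ccccc2)c(OCc2ccccc2)c1 | intermediate
32 | malonic acid | OC(=O)CC(=O)O | starting material
33 | 2-({(2S,3S)-7-(benzyloxy)-2-[3,4-bis(benzyloxy)phenyl]-3-(methoxycarbonyl)-2,3-dihydro-1-benzofuran-4-yl}methylidene)propanedioic acid | COC(=O)[C@H]1c2c(C=C(C(=O)O)C(=O)O)ccc(OCc3ccccc3)c2O[C@@H]1c1ccc(OCc2ccccc2)c(OCc2ccccc2)c1 | intermediate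
34 | (2E)-3-{(2S,3S)-7-(benzyloxy)-2-[3,4-bis(benzyloxy)phenyl]-3-(methoxycarbonyl)-2,3-dihydro-1-benzofuran-4-yl}prop-2-enoic acid | COC(=O)[C@H]1c2c(/C=C/C(=O)O)ccc(OCc3ccccc3)c2O[C@@H]1c1ccc(OCc2ccccc2)c(OCc2ccccc2)c1 | intermediate
35 | (R)-3-(3,4-dihydroxyphenyl)lactic acid (danshensu) | O[C@H](Cc1ccc(O)c(O)c1)C(=O)O | starting material
36 | benzyl (2R)-3-[3,4-bis(benzyloxy)phenyl]-2-hydroxypropanoate | O[C@H](Cc1ccc(OCc2ccccc2)c(OCc2ccccc2)c1)C(=O)OCc1ccccc1 | intermediate
37 | O-acylisourea of 34 (acyl N,N'-dicyclohexylcarbamimidate) | COC(=O)[C@H]1c2c(/C=C/C(=O)OC(=NC3CCCCC3)NC3CCCCC3)ccc(OCc3ccccc3)c2O[C@@H]1c1ccc(OCc2ccccc2)c(OCc2ccccc2)c1 | intermediate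
38 | benzyl (2R)-3-[3,4-bis(benzyloxy)phenyl]-2-{[(2E)-3-{(2S,3S)-7-(benzyloxy)-2-[3,4-bis(benzyloxy)phenyl]-3-(methoxycarbonyl)-2,3-dihydro-1-benzofuran-4-yl}prop-2-enoyl]oxy}propanoate | COC(=O)[C@H]1c2c(/C=C/C(=O)O[C@H](Cc3ccc(OCc4ccccc4)c(OCc4ccccc4)c3)C(=O)OCc3ccccc3)ccc(OCc3ccccc3)c2O[C@@H]1c1ccc(OCc2ccccc2)c(OCc2ccccc2)c1 | intermediate
39 | monomethyl lithospermate, (2R)-3-(3,4-dihydroxyphenyl)-2-{[(2E)-3-{(2S,3S)-2-(3,4-dihydroxyphenyl)-7-hydroxy-3-(methoxycarbonyl)-2,3-dihydro-1-benzofuran-4-yl}prop-2-enoyl]oxy}propanoic acid | COC(=O)[C@H]1c2c(/C=C/C(=O)O[C@H](Cc3ccc(O)c(O)c3)C(=O)O)ccc(O)c2O[C@@H]1c1ccc(O)c(O)c1 | target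

Total step count: 19. Longest linear sequence: 18 (steps 1–16, 18 and 19). Step 17 is the only side-branch step.

Steps most likely to fail

Step 9. Several processes threaten this step:
- The silyl group may migrate to the benzylic potassium alkoxide.
- The hindered alkoxide may add only slowly to dichloroacetylene.
- The benzylic ynol ether may be lost thermally by retro-ene or [3,3] pathways during work-up.

The fallback sets out from 17 and avoids any metal alkoxide. It assembles the two alkyne carbons one at a time. Formylation of 17 (formic acetic anhydride, pyridine, 0 °C) gives the formate F1. Wittig-type dichloromethylenation of its carbonyl group (PPh3, CCl4, THF, 60 °C) gives the 2,2-dichlorovinyl ether F2. n-BuLi at −78 °C then eliminates HCl to give 20 and exchanges chlorine for lithium. The route is rejoined at 21 and, after the aqueous quench, at 22.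

Step 10. Several processes threaten this step:
- Attack by a furan whose C3' position is substituted may be slow.
- The acetal may be opened by the Lewis-acidic catalyst or by traces of acid.
- Hydration of the ynol ether, or capture of the activated alkyne by ring A, may then take over.

The fallback sets out from 9, 12 and 36 and returns at 38. It leaves C4 unsubstituted during the benzannulation and installs the whole side chain afterwards by C–H functionalisation.
- Commercial furan-2-ylacetic acid is loaded on 9 as in step 5 to give the imide F3, and the boron aldol with 12 as in step 6 gives the syn aldol F4.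
- LiBH4 gives the diol F5, i-Pr3SiCl gives the silyl ether F6, and KH/trichloroethylene/n-BuLi gives the ynol ether F7.
- Ph3PAuNTf2 converts this unhindered furan, which matches the known substrates closely, into the phenol F8.
- BnBr/K2CO3 gives the benzyl ether F9, n-Bu4NF gives the alcohol F10, and the nitroxyl/NaClO2 oxidation gives the acid F11.
- Separately, 36 is acylated with acryloyl chloride and Et3N to the acrylate F12.
- F11 and F12 are joined by carboxylate-directed ortho C–H olefination (Pd(OAc)2, N-acetyl-L-isoleucine, KHCO3, O2, tert-amyl alcohol, 85 °C). This divalent-palladium reaction is known for arylacetic acids. It can reach only C4 here because the other ortho position is C7a. It gives the olefinated acid F13.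
- MeI/KHCO3 converts F13 into 38.

Step 19. Several processes threaten this step:
- The benzyl ester may be cleaved incompletely.
- The electron-rich benzylic C2–O1 bond may ionise.
- The liberated catechols may be alkylated or oxidised during the sixfold deprotection.

The fallback sets out from 30 and 35 and returns at 39. It removes the benzyl groups by hydrogenolysis before the alkene exists and finishes with a neutral deallylation.
- H2 and Pd/C in EtOAc convert 30 into the triphenol F14, and allyl bromide/K2CO3 gives the tris(allyl ether) F15.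
- 1 M HCl in THF gives the aldehyde F16, and malonic acid in pyridine/piperidine gives the propenoic acid F17.
- Danshensu 35 is converted with allyl bromide/K2CO3 into the triallyl lactate F18.
- DCC and 4-(dimethylamino)pyridine join F17 and F18 to the hexaallyl ester F19.
- Zerovalent palladium (Pd(PPh3)4, morpholine, THF, rt) transfers all six allyl groups to the amine and releases 39 without touching the alkene or the methyl ester.

Further compounds
F1 | step 9 | (1S,2R)-1-[3,4-bis(benzyloxy)phenyl]-2-[3-(1,3-dioxolan-2-yl)furan-2-yl]-3-[(triisopropylsilyl)oxy]propyl formate | CC(C)[Si](C(C)C)(C(C)C)OC[C@@H](c1occc1C1OCCO1)[C@H](OC=O)c1ccc(OCc2ccccc2)c(OCc2ccccc2)c1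
F2 | step 9 | {[(2R,3S)-3-[3,4-bis(benzyloxy)phenyl]-3-[(2,2-dichloroethenyl)oxy]-2-[3-(1,3-dioxolan-2-yl)furan-2-yl]propyl]oxy}triisopropylsilane | CC(C)[Si](C(C)C)(C(C)C)OC[C@@H](c1occc1C1OCCO1)[C@H](OC=C(Cl)Cl)c1ccc(OCc2ccccc2)c(OCc2ccccc2)c1
F3 | step 10 | (S)-4-benzyl-3-[2-(furan-2-yl)acetyl]-1,3-oxazolidin-2-one | O=C(Cc1ccco1)N1[C@@H](Cc2ccccc2)COC1=O
F4 | step 10 | (S)-4-benzyl-3-{(2R,3S)-3-[3,4-bis(benzyloxy)phenyl]-2-(furan-2-yl)-3-hydroxypropanoyl}-1,3-oxazolidin-2-one | O=C([C@@H](c1ccco1)[C@H](O)c1ccc(OCc2ccccc2)c(OCc2ccccc2)c1)N1[C@@H](Cc2ccccc2)COC1=O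
F5 | step 10 | (1S,2R)-1-[3,4-bis(benzyloxy)phenyl]-2-(furan-2-yl)propane-1,3-diol | OC[C@@H](c1ccco1)[C@H](O)c1ccc(OCc2ccccc2)c(OCc2ccccc2)c1
F6 | step 10 | (1S,2R)-1-[3,4-bis(benzyloxy)phenyl]-2-(furan-2-yl)-3-[(triisopropylsilyl)oxy]propan-1-ol | CC(C)[Si](C(C)C)(C(C)C)OC[C@@H](c1ccco1)[C@H](O)c1ccc(OCc2ccccc2)c(OCc2ccccc2)c1
F7 | step 10 | {[(2R,3S)-3-[3,4-bis(benzyloxy)phenyl]-3-(ethynyloxy)-2-(furan-2-yl)propyl]oxy}triisopropylsilane | CC(C)[Si](C(C)C)(C(C)C)OC[C@@H](c1ccco1)[C@H](OC#C)c1ccc(OCc2ccccc2)c(OCc2ccccc2)c1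
F8 | step 10 | (2S,3R)-2-[3,4-bis(benzyloxy)phenyl]-3-{[(triisopropylsilyl)oxy]methyl}-2,3-dihydro-1-benzofuran-7-ol | CC(C)[Si](C(C)C)(C(C)C)OC[C@H]1c2cccc(O)c2O[C@@H]1c1ccc(OCc2ccccc2)c(OCc2ccccc2)c1
F9 | step 10 | {[(2S,3R)-7-(benzyloxy)-2-[3,4-bis(benzyloxy)phenyl]-2,3-dihydro-1-benzofuran-3-yl]methoxy}triisopropylsilane | CC(C)[Si](C(C)C)(C(C)C)OC[C@H]1c2cccc(OCc3ccccc3)c2O[C@@H]1c1ccc(OCc2ccccc2)c(OCc2ccccc2)c1
F10 | step 10 | [(2S,3R)-7-(benzyloxy)-2-[3,4-bis(benzyloxy)phenyl]-2,3-dihydro-1-benzofuran-3-yl]methanol | OC[C@H]1c2cccc(OCc3ccccc3)c2O[C@@H]1c1ccc(OCc2ccccc2)c(OCc2ccccc2)c1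
F11 | step 10 | (2S,3S)-7-(benzyloxy)-2-[3,4-bis(benzyloxy)phenyl]-2,3-dihydro-1-benzofuran-3-carboxylic acid | OC(=O)[C@H]1c2cccc(OCc3ccccc3)c2O[C@@H]1c1ccc(OCc2ccccc2)c(OCc2ccccc2)c1
F12 | step 10 | benzyl (2R)-2-(acryloyloxy)-3-[3,4-bis(benzyloxy)phenyl]propanoate | C=CC(=O)O[C@H](Cc1ccc(OCc2ccccc2)c(OCc2ccccc2)c1)C(=O)OCc1ccccc1
F13 | step 10 | (2S,3S)-7-(benzyloxy)-4-[(1E)-3-{[(2R)-1-(benzyloxy)-3-[3,4-bis(benzyloxy)phenyl]-1-oxopropan-2-yl]oxy}-3-oxoprop-1-en-1-yl]-2-[3,4-bis(benzyloxy)phenyl]-2,3-dihydro-1-benzofuran-3-carboxylic acid | OC(=O)[C@H]1c2c(/C=C/C(=O)O[C@H](Cc3ccc(OCc4ccccc4)c(OCc4ccccc4)c3)C(=O)OCc3ccccc3)ccc(OCc3ccccc3)c2O[C@@H]1c1ccc(OCc2ccccc2)c(OCc2ccccc2)c1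
F14 | step 19 | methyl (2S,3S)-2-(3,4-dihydroxyphenyl)-4-(1,3-dioxolan-2-yl)-7-hydroxy-2,3-dihydro-1-benzofuran-3-carboxylate | COC(=O)[C@H]1c2c(C3OCCO3)ccc(O)c2O[C@@H]1c1ccc(O)c(O)c1
F15 | step 19 | methyl (2S,3S)-7-(allyloxy)-2-[3,4-bis(allyloxy)phenyl]-4-(1,3-dioxolan-2-yl)-2,3-dihydro-1-benzofuran-3-carboxylate | COC(=O)[C@H]1c2c(C3OCCO3)ccc(OCC=C)c2O[C@@H]1c1ccc(OCC=C)c(OCC=C)c1
F16 | step 19 | methyl (2S,3S)-7-(allyloxy)-2-[3,4-bis(allyloxy)phenyl]-4-formyl-2,3-dihydro-1-benzofuran-3-carboxylate | COC(=O)[C@H]1c2c(C=O)ccc(OCC=C)c2O[C@@H]1c1ccc(OCC=C)c(OCC=C)c1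
F17 | step 19 | (2E)-3-{(2S,3S)-7-(allyloxy)-2-[3,4-bis(allyloxy)phenyl]-3-(methoxycarbonyl)-2,3-dihydro-1-benzofuran-4-yl}prop-2-enoic acid | COC(=O)[C@H]1c2c(/C=C/C(=O)O)ccc(OCC=C)c2O[C@@H]1c1ccc(OCC=C)c(OCC=C)c1
F18 | step 19 | allyl (2R)-3-[3,4-bis(allyloxy)phenyl]-2-hydroxypropanoate | O[C@H](Cc1ccc(OCC=C)c(OCC=C)c1)C(=O)OCC=C
F19 | step 19 | allyl (2R)-3-[3,4-bis(allyloxy)phenyl]-2-{[(2E)-3-{(2S,3S)-7-(allyloxy)-2-[3,4-bis(allyloxy)phenyl]-3-(methoxycarbonyl)-2,3-dihydro-1-benzofuran-4-yl}prop-2-enoyl]oxy}propanoate | COC(=O)[C@H]1c2c(/C=C/C(=O)O[C@H](Cc3ccc(OCC=C)c(OCC=C)c3)C(=O)OCC=C)ccc(OCC=C)c2O[C@@H]1c1ccc(OCC=C)c(OCC=C)c1
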